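The synthesis hinges on cutting ring A at C5–C6. Ring A (C4a, C5, C6, C7, C8, C8a) bears oxygen on C5, C7 and C8a and the C4 acyl group on C4a, the pattern a polyketide chain gives when it is cyclised by C-acylation. Ring C is therefore built first as an (S)-dihydropyranone whose oxygen is O1 on C8a, and ring A is closed last by an intramolecular Claisen condensation that forms C5–C6, aromatises the ring and moves the side-chain alkene to C1''=C2'' in a single operation; only the 6-substituted flavanone can result. The precursor is a methyl 2-aryl-4-oxo-2,3-dihydropyran-5-carboxylate with a 2-oxo-(Z)-alk-3-enyl arm on the carbon that becomes C8a.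

Key step: step 9

Numbering: flavanone locants (O1, C2–C4, C4a, C5–C8, C8a; side chain C1''–C8'') are used for these atoms in precursor 16 as well; "6-methyl" in 10 is a pyranone locant.

Design remarks:
- The enone arm of 16 is made as the Z isomer. γ-Deprotonation of a Z-enone can only give the E-dienolate (allylic 1,3-strain), whereas an E-enone tends to give the Z-alkene (syn effect). The cis γ-hydrogens also lie within reach of a base held at O7.
- Ring B carries tert-butyldimethylsilyl ethers, so the end game needs fluoride and no acid. Acid would cyclise the electron-rich 2-hydroxystyrene onto the trisubstituted alkene.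
- The arm is attached by γ-acylation of a 6-methylpyranone, because an acylketene would acylate the free δ-hydroxyl first.
- Compound 16 should be kept cold and used at once, since O7 can lactonise onto the ester.

Assumption: with Chan's diene and aryl aldehydes the (S)-BINOL titanium catalyst is taken to add to the Si face and give the (S)-carbinol; the ee and sense of 7 would be checked before going on.

Step 1
Reactants: 1 3,4-dihydroxybenzaldehyde
Product: 2 3,4-bis(tert-butyldimethylsilyloxy)benzaldehyde
Conditions: TBSCl (2.4 equiv), imidazole (5 equiv), DMF, 0 °C to rt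
Reagents that add atoms: tert-butyldimethylsilyl chloride, CC(C)(C)[Si](C)(C)Cl
Why: Imidazole-promoted O-silylation of both phenols gives aryl silyl ethers that should tolerate the later amide bases and leave with fluoride at the end.

Step 2
Reactants: 3 methyl acetoacetate
Product: 4 methyl 3-(trimethylsilyloxy)but-2-enoate (E/Z mixture)
Conditions: TMSCl, Et3N, hexane, rt; filter, distil
Reagents that add atoms: chlorotrimethylsilane, C[Si](C)(C)Cl
Why: Silyl enol ether formation at the ketone of the β-keto ester, whose double-bond geometry is lost in the next step.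

Step 3
Reactants: 4 methyl 3-(trimethylsilyloxy)but-2-enoate
Product: 5 1-methoxy-1,3-bis(trimethylsilyloxy)buta-1,3-diene (Chan's diene)
Conditions: LiN(iPr)2, THF, −78 °C; then TMSCl, −78 °C to 0 °C
Reagents that add atoms: chlorotrimethylsilane, C[Si](C)(C)Cl
Why: γ-Deprotonation of the silyloxy crotonate and O-silylation of the ester dienolate give the bis-silyl dienol ether.

Step 4
Reactants: 2 3,4-bis(tert-butyldimethylsilyloxy)benzaldehyde, 5 Chan's diene
Product: 7 methyl (5S)-5-[3,4-bis(tert-butyldimethylsilyloxy)phenyl]-5-hydroxy-3-oxopentanoate, via bis-silylated aldol adduct 6 (not isolated)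
Conditions: Ti(OiPr)4 (10 mol %), (S)-BINOL (10 mol %), 4 Å MS, THF, −78 °C to rt; then TFA (cat.), THF/H2O, 0 °C
Reagents that add atoms: none
Why: Catalytic enantioselective vinylogous Mukaiyama aldol addition, in which the titanium (S)-BINOLate should expose the Si face of the aldehyde to the γ-carbon of the diene and so set the (S)-carbinol (the later C2), after which dilute acid cleaves the two trimethylsilyl groups of 6 and spares the aryl silyl ethers.

Step 5
Reactants: 7 methyl (5S)-5-[3,4-bis(tert-butyldimethylsilyloxy)phenyl]-5-hydroxy-3-oxopentanoate, 8 N,N-dimethylacetamide dimethyl acetal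
Product: 10 methyl (2S)-2-[3,4-bis(tert-butyldimethylsilyloxy)phenyl]-6-methyl-4-oxo-2,3-dihydro-4H-pyran-5-carboxylate, via enaminone 9 (not isolated)
Conditions: 8 (1.5 equiv), toluene, rt; then BF3·OEt2 (1.1 equiv), 0 °C
Reagents that add atoms: none
Why: Condensation of the active methylene with the amide acetal gives enaminone 9, and the Lewis acid lets the δ-hydroxyl displace dimethylamine by addition–elimination (a Maitland–Japp-type dihydropyranone synthesis), which closes ring C without touching the C–O bond of the stereocentre, so the (S) configuration is retained.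

Step 6
Reactants: 11 (S)-citronellal, 12 methyl bis(2,2,2-trifluoroethyl)phosphonoacetate
Product: 13 methyl (2Z,5S)-5,9-dimethyldeca-2,8-dienoate
Conditions: KN(SiMe3)2, 18-crown-6, THF, −78 °C
Reagents that add atoms: none
Why: Still–Gennari olefination, in which the trifluoroethyl phosphonate eliminates fast from the kinetic adduct under dissociating conditions and should give the Z-enoate selectively, the remote stereocentre of citronellal being untouched.

Step 7
Reactants: 13 methyl (2Z,5S)-5,9-dimethyldeca-2,8-dienoate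
Product: 14 (2Z,5S)-5,9-dimethyldeca-2,8-dienoic acid
Conditions: LiOH·H2O, THF/MeOH/H2O, 0 °C to rt; then 1 M HCl to pH 3
Reagents that add atoms: lithium hydroxide, [Li+].[OH-]
Why: Mild ester saponification, which should leave the Z double bond and the stereocentre alone and gives the acid needed for activation.

Step 8
Reactants: 10 methyl (2S)-2-[3,4-bis(tert-butyldimethylsilyloxy)phenyl]-6-methyl-4-oxo-2,3-dihydro-4H-pyran-5-carboxylate, 14 (2Z,5S)-5,9-dimethyldeca-2,8-dienoic acid
Product: 16 methyl (2S)-2-[3,4-bis(tert-butyldimethylsilyloxy)phenyl]-6-[(3Z,6S)-6,10-dimethyl-2-oxoundeca-3,9-dien-1-yl]-4-oxo-2,3-dihydro-4H-pyran-5-carboxylate, via acid chloride 15 (not isolated)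
Conditions: 14, 1-chloro-N,N,2-trimethylprop-1-en-1-amine, CH2Cl2, 0 °C; added to 10 (2.0 equiv) and LiN(SiMe3)2 (2.0 equiv), THF, −78 °C; AcOH, −78 °C; excess 10 recovered
Reagents that add atoms: none
Why: Vinylogous Claisen-type C-acylation, in which LiN(SiMe3)2 removes a proton from the 6-methyl group (the most acidic site, vinylogous to both the ketone and the ester) and the lithium dienolate is acylated at its γ-carbon by acid chloride 15, made under neutral conditions so that the Z geometry is kept, as is known for dioxinone dienolates; the second equivalent of dienolate takes up the acidic C8 proton of the product.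

Step 9
Reactants: 16 methyl (2S)-2-[3,4-bis(tert-butyldimethylsilyloxy)phenyl]-6-[(3Z,6S)-6,10-dimethyl-2-oxoundeca-3,9-dien-1-yl]-4-oxo-2,3-dihydro-4H-pyran-5-carboxylate
Product: 18 (2S)-2-[3,4-bis(tert-butyldimethylsilyloxy)phenyl]-6-[(1E,3S)-3,7-dimethylocta-1,6-dien-1-yl]-5,7-dihydroxy-2,3-dihydro-4H-chromen-4-one, via triketone tautomer 17 (not isolated)
Conditions: LiN(iPr)2 (3.0 equiv), THF, −78 °C to −20 °C; AcOH, −78 °C
Reagents that add atoms: none
Why: Proposed new method: LiN(iPr)2 first removes the C8 proton and then, held at the O7 lithium enolate, a C2'' proton that the Z-enone places next to O7; the dienolate attacks the ester carbon (C5) through C6, methoxide leaves, and triketone 17 enolises twice to the 5,7-diphenoxide, so that aromatisation makes the closure irreversible. The closest known reactions are the base-mediated Claisen (Dieckmann-type) cyclisation of 3,5,7-triketo esters to acylphloroglucinols and the α-selective C-acylation of dienolates made by γ-deprotonation of enoates. Ring A closes in a 6-(enolendo)-exo-trig mode, the C6=C7 enolate bond lying inside the new ring, and no stereocentre is formed. Regiochemistry is set by the substrate, since O1 already sits on C8a and C2'' could reach C5 only through an eight-membered ring, while O-acylation by O7 is reversible under the methoxide set free and C-acylation is not. The E geometry of C1''=C2'' follows from the Z-enone, in which allylic 1,3-strain against C7 turns C3'' outward during γ-deprotonation, as in the known conversion of (Z)-2-alkenoates into (E)-3-alkenoates. The C2 stereocentre survives as long as a C3 enolate does not expel O1, which the low temperature and the acetic acid quench in the cold should secure.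

Step 10
Reactants: 18 (2S)-2-[3,4-bis(tert-butyldimethylsilyloxy)phenyl]-6-[(1E,3S)-3,7-dimethylocta-1,6-dien-1-yl]-5,7-dihydroxy-2,3-dihydro-4H-chromen-4-one
Product: 19 (2S)-2-(3,4-dihydroxyphenyl)-6-[(1E,3S)-3,7-dimethylocta-1,6-dien-1-yl]-5,7-dihydroxy-2,3-dihydro-4H-chromen-4-one (CNP0230070.1)
Conditions: Bu4NF (2.4 equiv), AcOH (3 equiv), THF, 0 °C
Reagents that add atoms: none
Why: Fluoride-induced desilylation of the two aryl silyl ethers under acetic acid buffering, which avoids both the base that would open ring C at O1–C2 and the acid that would cyclise the 2-hydroxystyrene onto the trisubstituted alkene.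

Compound list
1 | 3,4-dihydroxybenzaldehyde | O=Cc1ccc(O)c(O)c1 | starting material
2 | 3,4-bis(tert-butyldimethylsilyloxy)benzaldehyde | O=Cc1ccc(O[Si](C)(C)C(C)(C)C)c(O[Si](C)(C)C(C)(C)C)c1 | intermediate
3 | methyl acetoacetate | CC(=O)CC(=O)OC | starting material
4 | methyl 3-(trimethylsilyloxy)but-2-enoate (E/Z mixture, geometry not carried on) | COC(=O)C=C(C)O[Si](C)(C)C | intermediate
5 | 1-methoxy-1,3-bis(trimethylsilyloxy)buta-1,3-diene (Chan's diene, C1=C2 geometry not defined) | COC(O[Si](C)(C)C)=CC(=C)O[Si](C)(C)C | intermediate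
6 | methyl (5S)-5-[3,4-bis(tert-butyldimethylsilyloxy)phenyl]-3,5-bis(trimethylsilyloxy)pent-2-enoate (silylated aldol adduct, enol ether geometry not defined) | COC(=O)C=C(O[Si](C)(C)C)C[C@H](O[Si](C)(C)C)c1ccc(O[Si](C)(C)C(C)(C)C)c(O[Si](C)(C)C(C)(C)C)c1 | intermediate
7 | methyl (5S)-5-[3,4-bis(tert-butyldimethylsilyloxy)phenyl]-5-hydroxy-3-oxopentanoate | COC(=O)CC(=O)C[C@H](O)c1ccc(O[Si](C)(C)C(C)(C)C)c(O[Si](C)(C)C(C)(C)C)c1 | intermediate
8 | N,N-dimethylacetamide dimethyl acetal (1,1-dimethoxy-N,N-dimethylethanamine) | CC(OC)(OC)N(C)C | starting material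
9 | methyl (5S)-5-[3,4-bis(tert-butyldimethylsilyloxy)phenyl]-2-[1-(dimethylamino)ethylidene]-5-hydroxy-3-oxopentanoate (enaminone, C=C geometry not defined) | COC(=O)C(=C(C)N(C)C)C(=O)C[C@H](O)c1ccc(O[Si](C)(C)C(C)(C)C)c(O[Si](C)(C)C(C)(C)C)c1 | intermediate
10 | methyl (2S)-2-[3,4-bis(tert-butyldimethylsilyloxy)phenyl]-6-methyl-4-oxo-2,3-dihydro-4H-pyran-5-carboxylate | CC1=C(C(=O)OC)C(=O)C[C@@H](c2ccc(O[Si](C)(C)C(C)(C)C)c(O[Si](C)(C)C(C)(C)C)c2)O1 | intermediate
11 | (S)-citronellal, (3S)-3,7-dimethyloct-6-enal | CC(C)=CCC[C@H](C)CC=O | starting material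
12 | methyl bis(2,2,2-trifluoroethyl)phosphonoacetate | COC(=O)CP(=O)(OCC(F)(F)F)OCC(F)(F)F | starting material
13 | methyl (2Z,5S)-5,9-dimethyldeca-2,8-dienoate | CC(C)=CCC[C@H](C)C/C=C\C(=O)OC | intermediate
14 | (2Z,5S)-5,9-dimethyldeca-2,8-dienoic acid | CC(C)=CCC[C@H](C)C/C=C\C(=O)O | intermediate
15 | (2Z,5S)-5,9-dimethyldeca-2,8-dienoyl chloride | CC(C)=CCC[C@H](C)C/C=C\C(=O)Cl | intermediate
16 | methyl (2S)-2-[3,4-bis(tert-butyldimethylsilyloxy)phenyl]-6-[(3Z,6S)-6,10-dimethyl-2-oxoundeca-3,9-dien-1-yl]-4-oxo-2,3-dihydro-4H-pyran-5-carboxylate (key-step precursor) | CC(C)=CCC[C@H](C)C/C=C\C(=O)CC1=C(C(=O)OC)C(=O)C[C@@H](c2ccc(O[Si](C)(C)C(C)(C)C)c(O[Si](C)(C)C(C)(C)C)c2)O1 | intermediate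
17 | (2S)-2-[3,4-bis(tert-butyldimethylsilyloxy)phenyl]-6-[(1E,3S)-3,7-dimethylocta-1,6-dien-1-yl]-2,3-dihydro-4H-chromene-4,5,7(6H,8H)-trione (present as lithium enolate, C6 configuration not defined) | CC(C)=CCC[C@H](C)/C=C/C1C(=O)CC2=C(C1=O)C(=O)C[C@@H](c1ccc(O[Si](C)(C)C(C)(C)C)c(O[Si](C)(C)C(C)(C)C)c1)O2 | intermediate
18 | (2S)-2-[3,4-bis(tert-butyldimethylsilyloxy)phenyl]-6-[(1E,3S)-3,7-dimethylocta-1,6-dien-1-yl]-5,7-dihydroxy-2,3-dihydro-4H-chromen-4-one | CC(C)=CCC[C@H](C)/C=C/c1c(O)cc2c(c1O)C(=O)C[C@@H](c1ccc(O[Si](C)(C)C(C)(C)C)c(O[Si](C)(C)C(C)(C)C)c1)O2 | intermediate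
19 | (2S)-2-(3,4-dihydroxyphenyl)-6-[(1E,3S)-3,7-dimethylocta-1,6-dien-1-yl]-5,7-dihydroxy-2,3-dihydro-4H-chromen-4-one | CC(C)=CCC[C@H](C)/C=C/c1c(O)cc2c(c1O)C(=O)C[C@@H](c1ccc(O)c(O)c1)O2 | target

Total step count: 10. Longest linear sequence: 7 steps (3 → 4 → 5 → 7 → 10 → 16 → 18 → 19); the aldehyde branch (step 1) joins at step 4 and the citronellal branch (steps 6–7) at step 8.

Steps most likely to fail

1. Step 9. The second deprotonation may take place at C3 instead of C2'', and warming may then expel O1 from the C3 enolate, with ring opening and loss of the C2 configuration; O7 may also acylate in place of C6. The fallback gives up building ring A and attaches the side chain to a bought flavanone by known cross-coupling. It sets out from none of the intermediates (commercial (2S)-eriodictyol stands in for 1–18) and comes back to the route at 19. (2S)-Eriodictyol is silylated (TBSCl, imidazole, DMF; the chelated 5-hydroxyl stays free) to the 3',4',7-tris-silyl ether F1. Iodination ortho to the free phenol (BnMe3N ICl2, CaCO3, CH2Cl2/MeOH) should give the 6-iodide F2. A Mizoroki–Heck reaction with commercial (S)-3,7-dimethylocta-1,6-diene (Pd(OAc)2, Bu4NCl, NaHCO3, DMF, 60 °C) should give the (E)-alkenyl flavanone F3, the 7-silyl ether of 18. Desilylation under the conditions of step 10 gives 19.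

2. Step 8. The dienolate may be acylated on oxygen, enolisation may occur at C3 instead of the methyl group, and Z-to-E leakage may arise through a vinylketene formed from the acid chloride. The fallback replaces acylation by aldol addition and oxidation; it sets out from 10 and 13 and comes back at 16. Reduction of 13 (iBu2AlH, CH2Cl2, −78 °C) gives the Z-allylic alcohol F4, and Dess–Martin oxidation (NaHCO3, CH2Cl2, 0 °C) gives the Z-enal F5, used at once. The lithium dienolate of 10 (LiN(SiMe3)2, THF, −78 °C) adds to it in a vinylogous aldol reaction to give the carbinol F6 as a mixture of epimers, and a second Dess–Martin oxidation gives 16.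

3. Step 5. The electron-rich benzylic carbinol may ionise or eliminate under the Lewis acid, or retro-aldol cleavage under the basic acetal may outrun ring closure. The fallback builds the pyranone by C-acylation and cyclodehydration; it sets out from 7 and comes back at 10. Silylation (Et3SiCl, imidazole, CH2Cl2) gives the triethylsilyl ether F7. Magnesium-mediated C-acetylation of the β-keto ester (MgCl2, pyridine, acetyl chloride, CH2Cl2, 0 °C) gives the tricarbonyl compound F8. Mild acid (PPTS, MeOH, rt, then toluene, 50 °C) removes the triethylsilyl group and cyclodehydrates to 10.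

Further compounds
F1 | step 9 | (2S)-2-[3,4-bis(tert-butyldimethylsilyloxy)phenyl]-7-(tert-butyldimethylsilyloxy)-5-hydroxy-2,3-dihydro-4H-chromen-4-one | O=C1C[C@@H](c2ccc(O[Si](C)(C)C(C)(C)C)c(O[Si](C)(C)C(C)(C)C)c2)Oc2cc(O[Si](C)(C)C(C)(C)C)cc(O)c21
F2 | step 9 | (2S)-2-[3,4-bis(tert-butyldimethylsilyloxy)phenyl]-7-(tert-butyldimethylsilyloxy)-5-hydroxy-6-iodo-2,3-dihydro-4H-chromen-4-one | O=C1C[C@@H](c2ccc(O[Si](C)(C)C(C)(C)C)c(O[Si](C)(C)C(C)(C)C)c2)Oc2cc(O[Si](C)(C)C(C)(C)C)c(I)c(O)c21
F3 | step 9 | (2S)-2-[3,4-bis(tert-butyldimethylsilyloxy)phenyl]-7-(tert-butyldimethylsilyloxy)-6-[(1E,3S)-3,7-dimethylocta-1,6-dien-1-yl]-5-hydroxy-2,3-dihydro-4H-chromen-4-one | CC(C)=CCC[C@H](C)/C=C/c1c(O[Si](C)(C)C(C)(C)C)cc2c(c1O)C(=O)C[C@@H](c1ccc(O[Si](C)(C)C(C)(C)C)c(O[Si](C)(C)C(C)(C)C)c1)O2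
F4 | step 8 | (2Z,5S)-5,9-dimethyldeca-2,8-dien-1-ol | CC(C)=CCC[C@H](C)C/C=C\CO
F5 | step 8 | (2Z,5S)-5,9-dimethyldeca-2,8-dienal | CC(C)=CCC[C@H](C)C/C=C\C=O
F6 | step 8 | methyl (2S)-2-[3,4-bis(tert-butyldimethylsilyloxy)phenyl]-6-[(3Z,6S)-2-hydroxy-6,10-dimethylundeca-3,9-dien-1-yl]-4-oxo-2,3-dihydro-4H-pyran-5-carboxylate (carbinol epimers) | CC(C)=CCC[C@H](C)C/C=C\C(O)CC1=C(C(=O)OC)C(=O)C[C@@H](c2ccc(O[Si](C)(C)C(C)(C)C)c(O[Si](C)(C)C(C)(C)C)c2)O1
F7 | step 5 | methyl (5S)-5-[3,4-bis(tert-butyldimethylsilyloxy)phenyl]-3-oxo-5-(triethylsilyloxy)pentanoate | COC(=O)CC(=O)C[C@H](O[Si](CC)(CC)CC)c1ccc(O[Si](C)(C)C(C)(C)C)c(O[Si](C)(C)C(C)(C)C)c1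
F8 | step 5 | methyl (5S)-2-acetyl-5-[3,4-bis(tert-butyldimethylsilyloxy)phenyl]-3-oxo-5-(triethylsilyloxy)pentanoate | COC(=O)C(C(C)=O)C(=O)C[C@H](O[Si](CC)(CC)CC)c1ccc(O[Si](C)(C)C(C)(C)C)c(O[Si](C)(C)C(C)(C)C)c1
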